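**Retrosynthetic overview**

1. The strategy rests on the single ring of the target, a cyclohexanol (C1 = CH carrying the chain C1'–C13', C2 = CMe2, C3–C5 = CH2, C6 = C(CH3)OH, chain and OH trans). This ring is the last two isoprene units of all-E geranylfarnesol, joined once (C1–C2) and hydrated at C6.
2. Last disconnection (the only ring, formed last): C1–C2 and C6–O are made together from geranylfarnesol by an engineered squalene-hopene cyclase that stops after ring one and captures water. Both stereocentres (1S,6S) are set there.
3. Geranylfarnesol is cut at C8–C9 (counted from CH2OH) into farnesyl phenyl sulfone and silyl-protected 8-bromogeraniol. The sulfonyl group sits on farnesyl C1 so that the allyl unit formed during its palladium/hydride removal has one secondary and one tertiary end and the E alkene is returned in place. With the sulfone on geranyl C8 both ends would be secondary and alkene regioisomers would be expected.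
4. The fragments come from (2E,6E)-farnesol (bromide, then sulfinate) and geraniol (silylation, SeO2 oxidation of the E methyl group, bromination).

Key step: step 9

Assumption: a cyclase variant with the required product profile is taken to be obtainable by screening focused libraries of the Alicyclobacillus acidocaldarius enzyme. The (1S,6S) configuration is the one given by the native fold of this enzyme family (the fold that gives 5α-H and 10β-CH3 in hopene), so the facial preference need not be inverted.

**Route**

Step 1
Reactants: 1 (2E,6E)-farnesol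
Product: 2 (2E,6E)-farnesyl bromide
Conditions: PBr3 (0.4 equiv), Et2O, −10 to 0 °C; used crude
Reagents that add atoms: phosphorus tribromide, BrP(Br)Br
Why: Bromination of a primary allylic alcohol with PBr3 goes through the phosphite ester and SN2 displacement at low temperature, which should keep both alkene geometries and avoid allylic transposition.

Step 2
Reactants: 2 (2E,6E)-farnesyl bromide
Product: 3 (2E,6E)-farnesyl phenyl sulfone
Conditions: PhSO2Na (1.3 equiv), DMF, 0 °C to rt
Reagents that add atoms: sodium benzenesulfinate, [Na+].[O-]S(=O)c1ccccc1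
Why: Sulfinate S-alkylation (SN2) of the primary allylic bromide in a dipolar aprotic solvent should give the allylic sulfone without touching the 2E alkene.

Step 3
Reactants: 4 geraniol
Product: 5 geranyl tert-butyldiphenylsilyl (TBDPS) ether
Conditions: TBDPSCl, imidazole, DMF, rt
Reagents that add atoms: tert-butyl(chloro)diphenylsilane, CC(C)(C)[Si](Cl)(c1ccccc1)c1ccccc1
Why: Imidazole-promoted silylation of the primary alcohol installs an ether that should withstand the mildly acidic SeO2 oxidation, n-BuLi and LiBHEt3 used later.

Step 4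
Reactants: 5 geranyl TBDPS ether
Product: 6 (2E,6E)-8-(tert-butyldiphenylsilyloxy)-2,6-dimethylocta-2,6-dien-1-ol
Conditions: SeO2 (0.1 equiv), t-BuOOH (2 equiv), salicylic acid (0.1 equiv), CH2Cl2, 0 °C to rt, stopped at partial conversion; SiO2
Reagents that add atoms: selenium dioxide (catalytic oxygen carrier), O=[Se]=O; tert-butyl hydroperoxide (stoichiometric oxygen source), CC(C)(C)OO
Why: Riley allylic oxidation (ene reaction of SeO2, then [2,3]-sigmatropic shift, t-BuOOH as reoxidant) hydroxylates the E methyl group of the terminal trisubstituted alkene because the C2 alkene is deactivated by the allylic oxygen, and stopping early should keep the over-oxidised enal minor and allow unreacted 5 to be recycled.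

Step 5
Reactants: 6 (2E,6E)-8-(tert-butyldiphenylsilyloxy)-2,6-dimethylocta-2,6-dien-1-ol
Product: 7 (2E,6E)-8-bromo-3,7-dimethylocta-2,6-dienyl TBDPS ether
Conditions: CBr4, PPh3, CH2Cl2, −20 to 0 °C
Reagents that add atoms: carbon tetrabromide, BrC(Br)(Br)Br
Why: In the Appel reaction the alkoxyphosphonium ion is displaced by bromide in an SN2 step under neutral conditions, which should preserve the 6E geometry and the silyl ether.

Step 6
Reactants: 3 (2E,6E)-farnesyl phenyl sulfone; 7 (2E,6E)-8-bromo-3,7-dimethylocta-2,6-dienyl TBDPS ether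
Product: 9 TBDPS ether of 9-(phenylsulfonyl)geranylfarnesol (both configurations at C9), via lithiated farnesyl phenyl sulfone 8 (not isolated)
Conditions: n-BuLi (1.05 equiv), THF, −78 °C; then 7, −78 to −30 °C
Reagents that add atoms: none
Why: Deprotonation next to the sulfonyl group gives a stabilised allylic carbanion that is alkylated at its α carbon by the primary allylic bromide in an SN2 step (allylic sulfone alkylation), forming the C8–C9 bond, and the new sulfonyl-bearing stereocentre is of no consequence because it becomes CH2 in step 7.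

Step 7
Reactants: 9 TBDPS ether of 9-(phenylsulfonyl)geranylfarnesol
Product: 10 (2E,6E,10E,14E)-geranylfarnesyl TBDPS ether
Conditions: PdCl2(dppp) (5 mol %), LiBHEt3 (2.5 equiv), THF, 0 °C
Reagents that add atoms: none
Why: In this Tsuji–Trost-type reductive desulfonylation, zerovalent palladium formed from PdCl2(dppp) ionises the allylic sulfone to a π-allyl complex and hydride is delivered to its secondary end (C9), so the C10=C11 alkene should be returned in place and E because the tertiary end does not undergo σ-allyl rotation.

Step 8
Reactants: 10 (2E,6E,10E,14E)-geranylfarnesyl TBDPS ether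
Product: 11 (2E,6E,10E,14E)-geranylfarnesol
Conditions: Bu4NF, THF, 0 °C to rt
Reagents that add atoms: none
Why: Fluoride cleaves the Si–O bond (desilylation) without affecting the skipped polyene or the allylic alcohol.

Step 9
Reactants: 11 (2E,6E,10E,14E)-geranylfarnesol
Product: 13 preluffariellolide A, via enzyme-bound C6 tertiary cation 12 (not isolated)
Conditions: engineered squalene-hopene cyclase variant (A. acidocaldarius enzyme, Asp376 kept, ring-B pocket mutated and selected by screening), E. coli whole cells, citrate buffer pH 6.0, 2-hydroxypropyl-β-cyclodextrin, 30–37 °C; EtOAc extraction, SiO2, unreacted 11 recycled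
Reagents that add atoms: water, O
Why: Proposed new method: the catalytic aspartic acid (Asp376) protonates C3 of the terminal isopropylidene, the neighbouring E alkene, held in a chair fold, attacks the developing C2 cation through C1, and the resulting C6 tertiary cation 12 is quenched by an active-site water instead of by the next alkene. The closest known reactions are the monocyclisation of geranylacetone and the cyclisations of farnesol and homofarnesol by engineered squalene-hopene cyclases, and the water-terminated formation of hopanol from squalene by the wild-type enzyme. The single ring closes in a 6-endo-trig mode with respect to the attacking C1=C6 alkene. Anti addition of C2 and water across this E alkene fixes C1 and C6 relative to each other (chain and hydroxyl trans-diequatorial, C6 methyl axial), and the chiral pocket, which presents the same alkene face as in hopene ring A formation, fixes both as S. The step needs initiation at the terminal alkene only, which is the one alkene that can reach the acid at the end of the hydrophobic channel while the allylic alcohol end stays at the entrance; it also needs arrest after ring one with hydration, which must come from substitutions at the ring-B wall (for example at Tyr420, Leu607, Phe365, Ile261 and Gly600) that misplace the C3'=C4' alkene and hold an ordered water at C6.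

**Compound list**

1 | (2E,6E)-farnesol | CC(C)=CCC/C(C)=C/CC/C(C)=C/CO | starting material
2 | (2E,6E)-farnesyl bromide | CC(C)=CCC/C(C)=C/CC/C(C)=C/CBr | intermediate
3 | (2E,6E)-farnesyl phenyl sulfone | CC(C)=CCC/C(C)=C/CC/C(C)=C/CS(=O)(=O)c1ccccc1 | intermediate
4 | geraniol | CC(C)=CCC/C(C)=C/CO | starting material
5 | geranyl TBDPS ether | CC(C)=CCC/C(C)=C/CO[Si](c1ccccc1)(c1ccccc1)C(C)(C)C | intermediate
6 | (2E,6E)-8-(tert-butyldiphenylsilyloxy)-2,6-dimethylocta-2,6-dien-1-ol | OC/C(C)=C/CC/C(C)=C/CO[Si](c1ccccc1)(c1ccccc1)C(C)(C)C | intermediate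
7 | (2E,6E)-8-bromo-3,7-dimethylocta-2,6-dienyl TBDPS ether | BrC/C(C)=C/CC/C(C)=C/CO[Si](c1ccccc1)(c1ccccc1)C(C)(C)C | intermediate
8 | lithiated farnesyl phenyl sulfone (α-sulfonyl carbanion, lithium salt) | [Li+].CC(C)=CCC/C(C)=C/CC/C(C)=C/[CH-]S(=O)(=O)c1ccccc1 | intermediate (not isolated)
9 | tert-butyl{[(2E,6E,10E,14E)-3,7,11,15,19-pentamethyl-9-(phenylsulfonyl)icosa-2,6,10,14,18-pentaen-1-yl]oxy}diphenylsilane, C9 racemic | CC(C)=CCC/C(C)=C/CC/C(C)=C/C(C/C(C)=C/CC/C(C)=C/CO[Si](c1ccccc1)(c1ccccc1)C(C)(C)C)S(=O)(=O)c1ccccc1 | intermediate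
10 | (2E,6E,10E,14E)-geranylfarnesyl TBDPS ether | CC(C)=CCC/C(C)=C/CC/C(C)=C/CC/C(C)=C/CC/C(C)=C/CO[Si](c1ccccc1)(c1ccccc1)C(C)(C)C | intermediate
11 | (2E,6E,10E,14E)-geranylfarnesol (3,7,11,15,19-pentamethylicosa-2,6,10,14,18-pentaen-1-ol) | CC(C)=CCC/C(C)=C/CC/C(C)=C/CC/C(C)=C/CC/C(C)=C/CO | intermediate
12 | enzyme-bound monocyclic C6 tertiary cation, C1 configured as in 13 | C/C(=C\CO)CC/C=C(\C)CC/C=C(\C)CC[C@H]1C(C)(C)CCC[C+]1C | intermediate (not isolated)
13 | preluffariellolide A, (1S,2S)-2-[(3E,7E,11E)-13-hydroxy-3,7,11-trimethyltrideca-3,7,11-trien-1-yl]-1,3,3-trimethylcyclohexan-1-ol | C/C(=C\CO)CC/C=C(\C)CC/C=C(\C)CC[C@H]1C(C)(C)CCC[C@]1(C)O | target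

**Step count**

Total: 9 steps. Longest linear sequence: 7 steps (steps 3, 4, 5, 6, 7, 8, 9 from geraniol).

**Steps most likely to fail**

Step 9 (key step). The cascade may fail to stop after ring one (polycyclic products), may end by proton loss to an exo- or endocyclic alkene instead of hydration, or may not reach useful conversion with the C25 alcohol. The fallback uses known chemistry, sets out from geraniol 4 and farnesol 1, and comes back at 13. The ring is built as a C10 sulfone and joined to a C15 chain at C1'–C2'.
- Ring fragment: geraniol 4 is brominated (PBr3, Et2O, 0 °C) to geranyl bromide F1 and treated with PhSO2Na in DMF to give geranyl phenyl sulfone F2.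
- Hg(OCOCF3)2 in MeNO2 at −20 °C should induce a divalent mercury-initiated cationic cyclisation with trifluoroacetate capture anti to the new C–C bond, giving the racemic trans organomercurial trifluoroacetate F3.
- NaBH4 in aqueous NaOH should demercurate and saponify F3 to the racemic trans hydroxy sulfone F4; alkene by-products from proton loss are removed by chromatography.
- Preparative chromatography on a chiral stationary phase should give the (1S,2S) hydroxy sulfone F5.
- Chain fragment: farnesol 1 is silylated (TBDPSCl, imidazole) to farnesyl TBDPS ether F6, oxidised (SeO2, t-BuOOH) to the 12-hydroxyfarnesyl TBDPS ether F7 and brominated (CBr4, PPh3) to the 12-bromofarnesyl TBDPS ether F8.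
- Coupling: the dianion of F5 (n-BuLi, 2.2 equiv, THF/DMPU, −78 °C) is alkylated with F8 to give the coupled hydroxy sulfone F9.
- Na/Hg amalgam with Na2HPO4 in MeOH/THF at −20 °C removes the now non-allylic sulfonyl group to give the TBDPS ether of the target F10, and Bu4NF in THF gives 13.

Step 7. Hydride may be delivered in part to the tertiary end of the allyl unit, or the allyl complex may equilibrate, giving alkene regio- or stereoisomers that are hard to separate from 10. The fallback avoids the sulfone altogether, sets out from 1 and 7, and comes back at 10. Farnesol 1 is converted by Corey–Kim chlorination (N-chlorosuccinimide, Me2S, CH2Cl2, −40 to 0 °C) to farnesyl chloride F11. Activated barium metal (from BaI2 and lithium biphenylide, THF) at −78 °C should give farnesylbarium chloride F12. This allylbarium reagent is known to couple with allylic bromides at its α carbon with retention of alkene geometry, and with 7 it should give 10 directly.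

Step 4. The oxidation may stall, run on to the enal, attack other allylic positions or cost part of the silyl group. The fallback builds the E allylic alcohol end by olefination, sets out from 5, and comes back at 6. mCPBA (1 equiv, CH2Cl2, 0 °C) should epoxidise the more electron-rich terminal alkene to the 6,7-epoxide F13. HIO4·2H2O in THF/Et2O at 0 °C cleaves it to the C7 aldehyde F14. Wittig reaction with Ph3P=C(CH3)CO2Et in CH2Cl2 should give the E enoate F15, and i-Bu2AlH in CH2Cl2 at −78 °C reduces it to 6.

**Further compounds**

F1 | step 9 | geranyl bromide | CC(C)=CCC/C(C)=C/CBr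
F2 | step 9 | geranyl phenyl sulfone | CC(C)=CCC/C(C)=C/CS(=O)(=O)c1ccccc1
F3 | step 9 | racemic 1,3,3-trimethyl-2-[(phenylsulfonyl)methyl]-4-(trifluoroacetoxymercurio)cyclohexyl trifluoroacetate, all three ring substituents equatorial, both enantiomers | O=S(=O)(c1ccccc1)C[C@H]1C(C)(C)[C@@H]([Hg]OC(=O)C(F)(F)F)CC[C@]1(C)OC(=O)C(F)(F)F.O=S(=O)(c1ccccc1)C[C@@H]1C(C)(C)[C@H]([Hg]OC(=O)C(F)(F)F)CC[C@@]1(C)OC(=O)C(F)(F)F
F4 | step 9 | racemic trans-1,3,3-trimethyl-2-[(phenylsulfonyl)methyl]cyclohexan-1-ol, both enantiomers | O=S(=O)(c1ccccc1)C[C@H]1C(C)(C)CCC[C@]1(C)O.O=S(=O)(c1ccccc1)C[C@@H]1C(C)(C)CCC[C@@]1(C)O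
F5 | step 9 | (1S,2S)-1,3,3-trimethyl-2-[(phenylsulfonyl)methyl]cyclohexan-1-ol | O=S(=O)(c1ccccc1)C[C@H]1C(C)(C)CCC[C@]1(C)O
F6 | step 9 | (2E,6E)-farnesyl TBDPS ether | CC(C)=CCC/C(C)=C/CC/C(C)=C/CO[Si](c1ccccc1)(c1ccccc1)C(C)(C)C
F7 | step 9 | (2E,6E,10E)-12-(tert-butyldiphenylsilyloxy)-2,6,10-trimethyldodeca-2,6,10-trien-1-ol | OC/C(C)=C/CC/C(C)=C/CC/C(C)=C/CO[Si](c1ccccc1)(c1ccccc1)C(C)(C)C
F8 | step 9 | (2E,6E,10E)-12-bromo-3,7,11-trimethyldodeca-2,6,10-trienyl TBDPS ether | BrC/C(C)=C/CC/C(C)=C/CC/C(C)=C/CO[Si](c1ccccc1)(c1ccccc1)C(C)(C)C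
F9 | step 9 | TBDPS ether of 1'-(phenylsulfonyl)preluffariellolide A, both configurations at C1' | CC(C)(C)[Si](c1ccccc1)(c1ccccc1)OC/C=C(\C)CC/C=C(\C)CC/C=C(\C)CC(S(=O)(=O)c1ccccc1)[C@H]1C(C)(C)CCC[C@]1(C)O
F10 | step 9 | TBDPS ether of preluffariellolide A (primary allylic oxygen silylated) | CC(C)(C)[Si](c1ccccc1)(c1ccccc1)OC/C=C(\C)CC/C=C(\C)CC/C=C(\C)CC[C@H]1C(C)(C)CCC[C@]1(C)O
F11 | step 7 | (2E,6E)-farnesyl chloride | CC(C)=CCC/C(C)=C/CC/C(C)=C/CCl
F12 | step 7 | (2E,6E)-farnesylbarium chloride | CC(C)=CCC/C(C)=C/CC/C(C)=C/C[Ba]Cl
F13 | step 4 | (2E)-6,7-epoxy-3,7-dimethyloct-2-enyl TBDPS ether, racemic | CC1(C)OC1CC/C(C)=C/CO[Si](c1ccccc1)(c1ccccc1)C(C)(C)C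
F14 | step 4 | (4E)-6-(tert-butyldiphenylsilyloxy)-4-methylhex-4-enal | O=CCC/C(C)=C/CO[Si](c1ccccc1)(c1ccccc1)C(C)(C)C
F15 | step 4 | ethyl (2E,6E)-8-(tert-butyldiphenylsilyloxy)-2,6-dimethylocta-2,6-dienoate | CCOC(=O)/C(C)=C/CC/C(C)=C/CO[Si](c1ccccc1)(c1ccccc1)C(C)(C)C
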